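Readings and results were computed from invented constants; scatter was added.

The constants were hidden from me, so I asked what the readings could give without them.

the same everywhere: starting material 21 mM; catalyst 42 µM

| charge | reagent | second substrate | temperature | remark | time |
|---|---|---|---|---|---|
| eta | 63 mM | 21 mM | 85 °C | run made earlier |  |
| midnight | 31.5 mM | 21.0 mM | 85 °C |  | 40 h |
| spring | 31.5 mM | 21.0 mM | 60 °C |  | 40 h |

- reactions considered so far: starting material + reagent + catalyst -> catalyst + target; second substrate + reagent + catalyst -> catalyst + second product; reagent + catalyst + target -> catalyst + over-reaction product
- the earlier runs do not show what temperature does; that part of a forecast is a guess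

1. which flask leads in amount of target, in percent of the starting material charged ("all alike" within 1.5 percentage points) (midnight / spring / all alike)
2. how much target is there at the end, in percent of the starting material charged: midnight
3. how much target is there at the end, in percent of the starting material charged: spring

Every step takes reagent and catalyst. So, at one temperature, I assumed both substrates ran on one clock, whatever the reagent level.

- eta (time / h: target / %, starting material / %): 0.333: 41.4, 57.9; 0.667: 63.2, 36.3; 1.50: 84.1, 14.1; 4.00: 93.0, 1.5

(each reading ± 0.3 percentage points)

I read the starting material column down. Its logarithm fell by 1.64 h⁻¹ in the first gap and by 0.896 h⁻¹ in the last, slower. I took that rate to follow the reagent. Per charge of starting material, the reagent began at 3.00 and stood near 2.79 in the first gap, so it stood near 1.52 in the last. The starting material averaged 5.62% over that gap. The reagent balance then left 46.7% of the second substrate. I dropped two terms that pull opposite ways: the reagent the second substrate took in the first gap, and the reagent taken by over-reaction. That gave the selectivity factor S, the logarithm of the fraction of starting material left over that of the fraction of second substrate left, of 3.78. It is a rough reading, since the last starting material reading is 1.5% with a scatter of 0.3 percentage points.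

Midnight holds 1.50 of reagent per charge against 2.00 for both substrates, less, which makes reagent the limiting reagent. The eta run's balance was short by 5.50% at its last reading, and I allowed 2.75% of over-reaction product for midnight. Solving the reagent balance with S left 5.68% of the starting material, so I expected 91.6% of target. For spring I kept S as a guess and expected the flasks to be alike.

The forecast differed: midnight leading, 84.5% for midnight and 81% for spring, holding that “the second substrate reacts about half as fast”.

    starting material + reagent + catalyst → catalyst + target (k = 2.80 × 10⁵ M⁻² h⁻¹, Ea = 36.0 kJ mol⁻¹)
    second substrate + reagent + catalyst → catalyst + second product (k = 73000 M⁻² h⁻¹, Ea = 38.0 kJ mol⁻¹)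
    reagent + catalyst + target → catalyst + over-reaction product (k = 4700 M⁻² h⁻¹, Ea = 37.0 kJ mol⁻¹)
    (constants at 60 °C)

Midnight gave 90.6% and spring 90.0%, so the result was all alike. At 40.0 h in spring, the making of target drew reagent at 0.55 of the rate at which the loss of second substrate drew it. S, read in the eta run at 85 °C, times the fractions left in spring, 7.2% over 50%, gives 0.544. A neighbour of spring charged with 36 mM of second substrate ended with 16% of its starting material, from which S gives 61.6% of its own charge of second substrate; that neighbour held 62.5%.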